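**Retrosynthetic overview**
1. Target 20 ← carbamate 19 (LiAlH4): the carbamate carbon becomes N‑CH3 and the phenol is already free.
2. 19 ← acyclic triyne 16 by an intramolecular hexadehydro‑Diels–Alder reaction: the benzene ring and the nitrogen ring of the tetrahydroisoquinoline form together, and the resulting 7,8‑aryne is captured by Et3SiOH at C8 (directed by the C6 methoxy group).
3. 16 ← bromoalkyne 12 + methoxyacetylide; 12 ← amine 10 ← (S)‑alkynol 7 + (R)‑but‑3‑yn‑2‑amine 8 (C1 from 8, C3 by SN2 inversion).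
4. 7 ← Sonogashira of bromonaphthalene 5 with (S)‑pent‑4‑yn‑2‑ol; 5 ← Heck / Friedel–Crafts benzannulation of 1 + 2.
5. Ring order: second naphthalene ring (step 2), then both isoquinoline rings at once (step 9).

Assumption: the SMILES fixes only C1 and C3 (both R); the biaryl axis is unspecified, so it is taken as it forms in step 9 (atropisomers, if a single one is wanted, separated by HPLC at 20).

**Step 1**
Reactants: 1 1‑bromo‑2‑iodo‑4‑methoxybenzene; 2 3‑methylbut‑3‑enoic acid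
Product: 3 (E)‑4‑(2‑bromo‑5‑methoxyphenyl)‑3‑methylbut‑3‑enoic acid
Conditions: Pd(OAc)2 (3 mol %), Bu4NCl, NaHCO3, DMF, 60 °C; aq. HCl work‑up
Reagents that add atoms: none
Why: Ligand‑free Heck (Jeffery) arylation engages only the carbon–iodine bond and the unsubstituted alkene terminus, the carboxylate of 2 cannot slip into conjugation, and the minor double‑bond isomers formed beside 3 all converge in step 2.

**Step 2**
Reactants: 3 (E)‑4‑(2‑bromo‑5‑methoxyphenyl)‑3‑methylbut‑3‑enoic acid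
Product: 4 5‑bromo‑8‑methoxy‑3‑methylnaphthalen‑1‑ol
Conditions: Eaton's reagent (P2O5 in MeSO3H), 45 °C
Reagents that add atoms: none
Why: Acid equilibrates the alkene isomers, intramolecular Friedel–Crafts acylation closes at the only free position next to the side chain (ortho to OMe, the other being blocked by Br), and the naphthalenone tautomerises to the naphthol.

**Step 3**
Reactants: 4 5‑bromo‑8‑methoxy‑3‑methylnaphthalen‑1‑ol
Product: 5 1‑bromo‑4,5‑dimethoxy‑7‑methylnaphthalene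
Conditions: MeI, K2CO3, DMF, 40 °C
Reagents that add atoms: iodomethane, CI
Why: Williamson O‑methylation of the peri‑hydrogen‑bonded naphthol is routine in DMF with mild warming.

**Step 4**
Reactants: 5 1‑bromo‑4,5‑dimethoxy‑7‑methylnaphthalene; 6 (S)‑pent‑4‑yn‑2‑ol
Product: 7 (2S)‑5‑(4,5‑dimethoxy‑7‑methylnaphthalen‑1‑yl)pent‑4‑yn‑2‑ol
Conditions: PdCl2(MeCN)2 (3 mol %), XPhos (9 mol %), Cs2CO3, MeCN, 80 °C
Reagents that add atoms: none
Why: Copper‑free Sonogashira coupling with a bulky biarylphosphine handles the electron‑rich, peri‑hindered bromide, tolerates the free alcohol and leaves the carbinol stereocentre untouched.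

**Step 5**
Reactants: 7 (2S)‑5‑(4,5‑dimethoxy‑7‑methylnaphthalen‑1‑yl)pent‑4‑yn‑2‑ol; 8 (R)‑but‑3‑yn‑2‑amine (sold as the hydrochloride, free‑based before use)
Product: 10 (2R)‑N‑[(2R)‑but‑3‑yn‑2‑yl]‑5‑(4,5‑dimethoxy‑7‑methylnaphthalen‑1‑yl)pent‑4‑yn‑2‑amine, via mesylate 9 (not isolated)
Conditions: MsCl, Et3N, CH2Cl2, 0 °C; then 8 (3 equiv), MeCN, 65 °C
Reagents that add atoms: none
Why: Mesylation followed by SN2 displacement with the small primary amine inverts the (S)‑carbinol carbon to the (R)‑configured future C3, while the future C1 arrives with its (R)‑centre ready‑made in 8.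

**Step 6**
Reactants: 10 (2R)‑N‑[(2R)‑but‑3‑yn‑2‑yl]‑5‑(4,5‑dimethoxy‑7‑methylnaphthalen‑1‑yl)pent‑4‑yn‑2‑amine
Product: 11 methyl N‑[(2R)‑but‑3‑yn‑2‑yl]‑N‑[(2R)‑5‑(4,5‑dimethoxy‑7‑methylnaphthalen‑1‑yl)pent‑4‑yn‑2‑yl]carbamate
Conditions: ClCO2Me, i‑Pr2NEt, CH2Cl2, 0 to 23 °C
Reagents that add atoms: methyl chloroformate, COC(=O)Cl
Why: N‑acylation to the carbamate removes the basicity and nucleophilicity of nitrogen (which would otherwise attack the aryne and the ynol ether) and installs the carbon that ends as N‑CH3.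

**Step 7**
Reactants: 11 methyl N‑[(2R)‑but‑3‑yn‑2‑yl]‑N‑[(2R)‑5‑(4,5‑dimethoxy‑7‑methylnaphthalen‑1‑yl)pent‑4‑yn‑2‑yl]carbamate
Product: 12 methyl N‑[(2R)‑4‑bromobut‑3‑yn‑2‑yl]‑N‑[(2R)‑5‑(4,5‑dimethoxy‑7‑methylnaphthalen‑1‑yl)pent‑4‑yn‑2‑yl]carbamate
Conditions: LiN(i‑Pr)2, THF, −78 °C; then BrCCl2CCl2Br, −78 °C
Reagents that add atoms: 1,2‑dibromo‑1,1,2,2‑tetrachloroethane, BrC(Cl)(Cl)C(Cl)(Cl)Br
Why: Deprotonation of the only acidic C–H (terminal alkyne) and bromination of the acetylide by a positive‑bromine donor at −78 °C gives the 1‑bromoalkyne without the ring bromination of the electron‑rich naphthalene that NBS would cause.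

**Step 8**
Reactants: 12 methyl N‑[(2R)‑4‑bromobut‑3‑yn‑2‑yl]‑N‑[(2R)‑5‑(4,5‑dimethoxy‑7‑methylnaphthalen‑1‑yl)pent‑4‑yn‑2‑yl]carbamate; 13 2‑chloro‑1,1‑dimethoxyethane
Product: 16 methyl N‑[(2R)‑6‑methoxyhexa‑3,5‑diyn‑2‑yl]‑N‑[(2R)‑5‑(4,5‑dimethoxy‑7‑methylnaphthalen‑1‑yl)pent‑4‑yn‑2‑yl]carbamate, via methoxyethynyllithium 14 (not isolated), via methoxyethynylcopper 15 (not isolated)
Conditions: 13, n‑BuLi/Et2NH (LiNEt2, 3.1 equiv), THF, −10 °C; CuI, 0 °C; then 12, pyridine, 0 to 23 °C (O2 excluded)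
Reagents that add atoms: none
Why: Proposed new method: triple elimination of the chloroacetal by lithium amide gives the base‑stable methoxyacetylide, whose copper acetylide should couple sp–sp with the 1‑bromoalkyne by oxidative addition and reductive elimination at copper, exactly as in a Cadiot–Chodkiewicz coupling (closest known type, together with copper alkoxyacetylides in Sonogashira‑type couplings); the methyl ynol ether has no β‑hydrogen on oxygen and so cannot fragment to a ketene.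

**Step 9**
Reactants: 16 methyl N‑[(2R)‑6‑methoxyhexa‑3,5‑diyn‑2‑yl]‑N‑[(2R)‑5‑(4,5‑dimethoxy‑7‑methylnaphthalen‑1‑yl)pent‑4‑yn‑2‑yl]carbamate
Product: 19 methyl (1R,3R)‑5‑(4,5‑dimethoxy‑7‑methylnaphthalen‑1‑yl)‑8‑hydroxy‑6‑methoxy‑1,3‑dimethyl‑3,4‑dihydroisoquinoline‑2(1H)‑carboxylate, via aryne 17 (not isolated), via triethylsilyl ether 18 (not isolated)
Conditions: Et3SiOH (15 equiv), 1,2‑dichlorobenzene (0.01 M), 160 °C, base‑washed sealed tube; then K2CO3, MeOH, 23 °C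
Reagents that add atoms: triethylsilanol, CC[Si](O)(CC)CC
Why: Proposed new method: a thermal hexadehydro‑Diels–Alder reaction (closest known type: triyne‑to‑benzyne cycloisomerisation through three‑atom tethers, here extended to a four‑atom carbamate tether whose two α‑branched arms are held on one face by allylic strain) joins the diyne carbon next to C1 to the alkyne carbon next to C4 and the methoxy terminus to the naphthyl terminus through a diradical stabilised by OMe and naphthyl, forming both rings of the isoquinoline and a 7,8‑aryne; the C6 methoxy group polarises the aryne as in 3‑methoxybenzyne so that the silanol O–H (no α‑C–H, hence no hydrogen‑transfer reduction, as for tertiary alcohols) adds with oxygen at C8 and hydrogen at C7, the silyl ether is methanolysed in the work‑up, and the two stereocentres are spectators.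

**Step 10**
Reactants: 19 methyl (1R,3R)‑5‑(4,5‑dimethoxy‑7‑methylnaphthalen‑1‑yl)‑8‑hydroxy‑6‑methoxy‑1,3‑dimethyl‑3,4‑dihydroisoquinoline‑2(1H)‑carboxylate
Product: 20 (1R,3R)‑5‑(4,5‑dimethoxy‑7‑methylnaphthalen‑1‑yl)‑6‑methoxy‑1,2,3‑trimethyl‑1,2,3,4‑tetrahydroisoquinolin‑8‑ol (ancistrocongoline B)
Conditions: LiAlH4 (5 equiv), THF, 66 °C; aq. potassium sodium tartrate, pH 8–9
Reagents that add atoms: none
Why: Hydride reduction of the N‑methoxycarbonyl group to N‑methyl is a standard carbamate reduction that touches neither the aryl ethers nor the two stereocentres, and the phenol is released from its aluminate on work‑up.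

**Compound list**
1 | 1‑bromo‑2‑iodo‑4‑methoxybenzene | COc1ccc(Br)c(I)c1 | starting material
2 | 3‑methylbut‑3‑enoic acid | C=C(C)CC(=O)O | starting material
3 | (E)‑4‑(2‑bromo‑5‑methoxyphenyl)‑3‑methylbut‑3‑enoic acid | COc1ccc(Br)c(/C=C(\C)CC(=O)O)c1 | intermediate
4 | 5‑bromo‑8‑methoxy‑3‑methylnaphthalen‑1‑ol | COc1ccc(Br)c2cc(C)cc(O)c12 | intermediate
5 | 1‑bromo‑4,5‑dimethoxy‑7‑methylnaphthalene | COc1ccc(Br)c2cc(C)cc(OC)c12 | intermediate
6 | (S)‑pent‑4‑yn‑2‑ol | C[C@H](O)CC#C | starting material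
7 | (2S)‑5‑(4,5‑dimethoxy‑7‑methylnaphthalen‑1‑yl)pent‑4‑yn‑2‑ol | C[C@H](O)CC#Cc1ccc(OC)c2c(OC)cc(C)cc12 | intermediate
8 | (R)‑but‑3‑yn‑2‑amine | C[C@@H](N)C#C | starting material
9 | (2S)‑5‑(4,5‑dimethoxy‑7‑methylnaphthalen‑1‑yl)pent‑4‑yn‑2‑yl methanesulfonate | C[C@H](OS(C)(=O)=O)CC#Cc1ccc(OC)c2c(OC)cc(C)cc12 | intermediate
10 | (2R)‑N‑[(2R)‑but‑3‑yn‑2‑yl]‑5‑(4,5‑dimethoxy‑7‑methylnaphthalen‑1‑yl)pent‑4‑yn‑2‑amine | C[C@@H](N[C@H](C)C#C)CC#Cc1ccc(OC)c2c(OC)cc(C)cc12 | intermediate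
11 | methyl N‑[(2R)‑but‑3‑yn‑2‑yl]‑N‑[(2R)‑5‑(4,5‑dimethoxy‑7‑methylnaphthalen‑1‑yl)pent‑4‑yn‑2‑yl]carbamate | C[C@@H](N(C(=O)OC)[C@H](C)C#C)CC#Cc1ccc(OC)c2c(OC)cc(C)cc12 | intermediate
12 | methyl N‑[(2R)‑4‑bromobut‑3‑yn‑2‑yl]‑N‑[(2R)‑5‑(4,5‑dimethoxy‑7‑methylnaphthalen‑1‑yl)pent‑4‑yn‑2‑yl]carbamate | C[C@@H](N(C(=O)OC)[C@H](C)C#CBr)CC#Cc1ccc(OC)c2c(OC)cc(C)cc12 | intermediate
13 | 2‑chloro‑1,1‑dimethoxyethane | COC(CCl)OC | starting material
14 | methoxyethynyllithium | [Li]C#COC | intermediate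
15 | methoxyethynylcopper | [Cu]C#COC | intermediate
16 | methyl N‑[(2R)‑6‑methoxyhexa‑3,5‑diyn‑2‑yl]‑N‑[(2R)‑5‑(4,5‑dimethoxy‑7‑methylnaphthalen‑1‑yl)pent‑4‑yn‑2‑yl]carbamate | C[C@@H](N(C(=O)OC)[C@H](C)C#CC#COC)CC#Cc1ccc(OC)c2c(OC)cc(C)cc12 | intermediate
17 | methyl (1R,3R)‑7,8‑didehydro‑5‑(4,5‑dimethoxy‑7‑methylnaphthalen‑1‑yl)‑6‑methoxy‑1,3‑dimethyl‑3,4‑dihydroisoquinoline‑2(1H)‑carboxylate (7,8‑aryne) | COC1=C(c3ccc(OC)c4c(OC)cc(C)cc34)C2=C(C#C1)[C@@H](C)N(C(=O)OC)[C@H](C)C2 | intermediate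
18 | methyl (1R,3R)‑5‑(4,5‑dimethoxy‑7‑methylnaphthalen‑1‑yl)‑6‑methoxy‑1,3‑dimethyl‑8‑(triethylsilyloxy)‑3,4‑dihydroisoquinoline‑2(1H)‑carboxylate | COc1cc(O[Si](CC)(CC)CC)c2c(c1-c1ccc(OC)c3c(OC)cc(C)cc13)C[C@@H](C)N(C(=O)OC)[C@@H]2C | intermediate
19 | methyl (1R,3R)‑5‑(4,5‑dimethoxy‑7‑methylnaphthalen‑1‑yl)‑8‑hydroxy‑6‑methoxy‑1,3‑dimethyl‑3,4‑dihydroisoquinoline‑2(1H)‑carboxylate | COc1cc(O)c2c(c1-c1ccc(OC)c3c(OC)cc(C)cc13)C[C@@H](C)N(C(=O)OC)[C@@H]2C | intermediate
20 | (1R,3R)‑5‑(4,5‑dimethoxy‑7‑methylnaphthalen‑1‑yl)‑6‑methoxy‑1,2,3‑trimethyl‑1,2,3,4‑tetrahydroisoquinolin‑8‑ol (ancistrocongoline B) | COc1cc(O)c2c(c1-c1ccc(OC)c3c(OC)cc(C)cc13)C[C@@H](C)N(C)[C@@H]2C | target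

**Step count and risks**
Total steps: 10. Longest linear sequence: 10 (1 → 20).

Most likely to fail, with one fallback each:

1. Step 9. A four‑atom tether cyclises far more slowly than the usual three‑atom ones, the methoxydiyne must survive 160 °C in the presence of a silanol, and some capture at C7 is possible. The fallback replaces the thermal aryne route by a metal‑catalysed [2+2+2] cyclotrimerisation. It sets out from 11, which is deprotonated (LiN(i‑Pr)2) and borylated with 2‑isopropoxy‑4,4,5,5‑tetramethyl‑1,3,2‑dioxaborolane to give the alkynyl pinacol boronate F1. Separately, 13 is converted with NaNH2 in liquid NH3 and an NH4Cl quench into methoxyacetylene F2. F1 and F2 (slow addition) are combined with a cationic monovalent rhodium catalyst, [Rh(cod)2]BF4/BINAP, in 1,2‑dichloroethane to form the benzene ring and the nitrogen ring together as the aryl pinacol boronate F3. The bulky boryl terminus and the polarised ynol ether are expected to place the methoxy carbon next to the naphthyl‑bearing carbon, but this regiochemistry is unproven and the regioisomer would have to be removed by chromatography. Oxidation of F3 with NaBO3 in THF/water comes back to the route at 19.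

2. Step 8. The copper methoxyacetylide may homocouple or decompose, and the alkoxydiyne is fragile. The fallback sets out from 12 and from 14. 14 is quenched with Bu3SnCl to give distillable tributyl(methoxyethynyl)stannane F4, which is then joined to 12 by a Stille coupling under neutral conditions (Pd(PPh3)4, zerovalent palladium, THF, 23 °C). This separates the generation of the ynol ether nucleophile from the coupling and comes back to the route at 16.

3. Step 5. The secondary homopropargylic mesylate may eliminate to the enyne or react sluggishly. The fallback sets out from 7 and 8. 8 is converted with 2‑nitrobenzenesulfonyl chloride/Et3N into the 2‑nitrobenzenesulfonamide F5, which is condensed with 7 under Mitsunobu conditions (PPh3, diisopropyl azodicarboxylate, THF; inversion at the carbinol carbon) to the tertiary sulfonamide F6. Removal of the sulfonyl group with PhSH/K2CO3 in MeCN comes back to the route at 10.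

**Further compounds**
F1 | step 9 | methyl N‑[(2R)‑4‑(4,4,5,5‑tetramethyl‑1,3,2‑dioxaborolan‑2‑yl)but‑3‑yn‑2‑yl]‑N‑[(2R)‑5‑(4,5‑dimethoxy‑7‑methylnaphthalen‑1‑yl)pent‑4‑yn‑2‑yl]carbamate | C[C@@H](N(C(=O)OC)[C@H](C)C#CB1OC(C)(C)C(C)(C)O1)CC#Cc1ccc(OC)c2c(OC)cc(C)cc12
F2 | step 9 | methoxyacetylene | COC#C
F3 | step 9 | methyl (1R,3R)‑5‑(4,5‑dimethoxy‑7‑methylnaphthalen‑1‑yl)‑6‑methoxy‑1,3‑dimethyl‑8‑(4,4,5,5‑tetramethyl‑1,3,2‑dioxaborolan‑2‑yl)‑3,4‑dihydroisoquinoline‑2(1H)‑carboxylate | COc1cc(B2OC(C)(C)C(C)(C)O2)c2c(c1-c1ccc(OC)c3c(OC)cc(C)cc13)C[C@@H](C)N(C(=O)OC)[C@@H]2C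
F4 | step 8 | tributyl(methoxyethynyl)stannane | CCCC[Sn](CCCC)(CCCC)C#COC
F5 | step 5 | N‑[(2R)‑but‑3‑yn‑2‑yl]‑2‑nitrobenzenesulfonamide | C#C[C@@H](C)NS(=O)(=O)c1ccccc1[N+](=O)[O-]
F6 | step 5 | N‑[(2R)‑but‑3‑yn‑2‑yl]‑N‑[(2R)‑5‑(4,5‑dimethoxy‑7‑methylnaphthalen‑1‑yl)pent‑4‑yn‑2‑yl]‑2‑nitrobenzenesulfonamide | C[C@@H](N([C@H](C)C#C)S(=O)(=O)c1ccccc1[N+](=O)[O-])CC#Cc1ccc(OC)c2c(OC)cc(C)cc12
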